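**Plan** (carotane numbering: C1 quaternary carbon, C4 carbinol, C5 ring-fusion CH, C6 ester carbon, C8=C9 alkene)
- Cuts, in retrosynthetic order: the C6–O salicylate ester; the C8=C9 alkene (metathesis); the C6–C7 bond (methallyl addition to a C6 acyl group); then, in one operation, the C4–C5 ring bond and a temporary C4–O–C6 lactone bond; last the C1–CH3 bond.
- Enabling feature: on the five-membered ring the tertiary C4 oxygen and C6 (on C5) are cis on adjacent carbons, so the target hides a cis-fused β-lactone (four-membered ring O–C4–C5–C6).
- Forward: a cyclopentenone receives the C1 methyl; acylation and retro-Claisen cleavage open it to an acyclic 6-oxo acid; the keto acid closes to cyclopentane plus β-lactone in one step; the lactone is opened and the cycloheptene is closed by metathesis.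
- Stereochemistry: C1 from a copper-catalysed asymmetric conjugate methylation; C4 and C5 from the isothiourea catalyst, with the lactone enforcing cis; C6 from hydride delivery directed by the C4 hydroxyl.

Key step: step 5

Assumption: the sense of induction of the carbene ligand (step 2) and of the isothiourea (step 5) would be fixed in a trial run, and the enantiomer that gives the configurations drawn is the one used.

**Step 1**
Reactants: 1 3-ethoxycyclopent-2-en-1-one; 2 allylmagnesium bromide
Product: 4 3-allylcyclopent-2-en-1-one, via 1-allyl-3-ethoxycyclopent-2-en-1-ol 3 (not isolated)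
Conditions: allylMgBr (1.2 equiv), THF/Et2O, 0 °C; then 1 M HCl, 0 °C, 15 min
Reagents that add atoms: allylmagnesium bromide, C=CC[Mg]Br
Why: Stork–Danheiser alkylative carbonyl transposition: 1,2-addition to the vinylogous ester, then brief cold acid ionises the tertiary allylic alcohol and hydrolyses the enol ether to the 3-substituted enone, the short acid contact keeping the allyl double bond out of conjugation.

**Step 2**
Reactants: 4 3-allylcyclopent-2-en-1-one; 5 trimethylaluminium
Product: 7 (R)-3-allyl-3-methylcyclopentan-1-one, via dimethylaluminium enolate 6 (not isolated)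
Conditions: AlMe3 (3 equiv), Cu(OTf)2 (5 mol %), [Ag(L*)]2 (2.5 mol %; L* = enantiopure N-(2-sulfonatoaryl)-4,5-diphenylimidazolin-2-ylidene), THF, −78 °C; then 1 M HCl
Reagents that add atoms: trimethylaluminium, C[Al](C)C
Why: Copper-catalysed asymmetric conjugate addition of a trialkylaluminium to a β-substituted cyclopentenone is a known route to all-carbon quaternary centres in five-membered rings; the chiral carbene–copper complex selects the enone face and so sets C1 (R), and the aluminium enolate is protonated on work-up.

**Step 3**
Reactants: 7 (R)-3-allyl-3-methylcyclopentan-1-one; 8 isobutyryl chloride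
Product: 9 (4S)-4-allyl-2-isobutyryl-4-methylcyclopentan-1-one (C2 epimers and enol forms)
Conditions: i-PrCOCl (1.2 equiv), MgBr2·OEt2 (2.5 equiv), i-Pr2NEt (3 equiv), CH2Cl2, 0 → 23 °C; 1 M HCl
Reagents that add atoms: isobutyryl chloride, CC(C)C(Cl)=O
Why: Soft-enolisation C-acylation (magnesium enolate plus acid chloride) gives the 1,3-diketone, the acyl group entering at the α-methylene remote from the quaternary carbon because the other α-position is neopentylic; the new α-centre is destroyed in step 4 and needs no control.

**Step 4**
Reactants: 9 (4S)-4-allyl-2-isobutyryl-4-methylcyclopentan-1-one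
Product: 10 (R)-3-allyl-3,7-dimethyl-6-oxooctanoic acid
Conditions: 2 M aq. NaOH, 90 °C; then HCl to pH 2
Reagents that add atoms: sodium hydroxide, [Na+].[OH-]
Why: Retro-Claisen cleavage of a 2-acylcyclopentanone: hydroxide adds to the strained ring carbonyl rather than the hindered isopropyl ketone and the C1–C2 bond of 9 breaks, so the ring carbonyl becomes acid carbon C6 and the isobutyryl carbonyl becomes ketone C4, with the non-enolisable C1 centre untouched.

**Step 5**
Reactants: 10 (R)-3-allyl-3,7-dimethyl-6-oxooctanoic acid
Product: 12 (1R,2R,5R)-2-allyl-5-isopropyl-2-methyl-6-oxabicyclo[3.2.0]heptan-7-one, via tosyl mixed anhydride 11 (not isolated)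
Conditions: TsCl (1.3 equiv), (R)-HBTM (20 mol %), LiCl (1 equiv), i-Pr2NEt (4 equiv), CH2Cl2, 23 °C, slow addition of 10
Reagents that add atoms: none
Why: Tosyl chloride converts the acid into mixed anhydride 11, the isothiourea is acylated at nitrogen and i-Pr2NEt removes a C5 proton to give a catalyst-bound ammonium enolate, whose intramolecular aldol addition to the LiCl-activated isopropyl ketone forms the C4–C5 bond before the C4 alkoxide attacks acyl carbon C6, closing the β-lactone and releasing the catalyst. The closest known reaction type is the isothiourea- or cinchona-catalysed aldol-lactonisation of keto acids to bicyclic β-lactones bearing tertiary carbinol carbons. The cyclopentane closes 5-exo-trig at the ketone carbonyl (enolexo with respect to the enolate) and the oxetanone closes 4-exo-trig at the acyl ammonium carbonyl. C5 is set by the catalyst, whose phenyl-bearing stereocentre shields one enolate face, and C4 follows from C5 because a four-membered lactone can only be cis-fused to the cyclopentane, so the C4 oxygen and C6 end cis. The step needs facial selectivity relative to the existing C1 centre (C6 cis to the C1 methyl) and enolisation at C5 only: methyl and allyl on C1 are nearly equal in size, so the substrate has almost no bias and the catalyst enantiomer decides, while only the α-protons of the acyl ammonium ion are acidic enough for i-Pr2NEt, leaving the ketone un-enolised. Geminal substitution at C1 and slow addition of 10 favour ring closure over ketene dimerisation.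

**Step 6**
Reactants: 12 (1R,2R,5R)-2-allyl-5-isopropyl-2-methyl-6-oxabicyclo[3.2.0]heptan-7-one; 13 N,O-dimethylhydroxylamine hydrochloride
Product: 14 (1R,2R,5R)-5-allyl-2-hydroxy-2-isopropyl-N-methoxy-N,5-dimethylcyclopentane-1-carboxamide
Conditions: MeNHOMe·HCl (3 equiv), i-PrMgCl (6 equiv), THF, −20 → 0 °C; sat. aq. NH4Cl
Reagents that add atoms: N,O-dimethylhydroxylamine hydrochloride, CNOC.Cl
Why: Aminolysis of the strained β-lactone by the magnesium amide (Weinreb amide formation) cleaves the acyl C6–O bond, since the alkyl-oxygen carbon C4 is tertiary, so C4 and C5 keep their configuration and the C4 hydroxyl is unmasked without a strong Lewis acid that could ionise C4–O.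

**Step 7**
Reactants: 14 (1R,2R,5R)-5-allyl-2-hydroxy-2-isopropyl-N-methoxy-N,5-dimethylcyclopentane-1-carboxamide; 15 methallylmagnesium chloride
Product: 17 1-[(1R,2R,5R)-5-allyl-2-hydroxy-2-isopropyl-5-methylcyclopentyl]-3-methylbut-3-en-1-one, via magnesium hemiaminal chelate 16 (not isolated)
Conditions: methallylMgCl (3 equiv), THF, −78 → −20 °C; cold sat. aq. NH4Cl
Reagents that add atoms: methallylmagnesium chloride, CC(=C)C[Mg]Cl
Why: Weinreb ketone synthesis with an allylic Grignard reagent: one equivalent deprotonates the C4 hydroxyl, a second adds to the hindered amide through a six-membered allyl-transfer transition state, and chelate 16 holds the ketone oxidation level until the cold buffered quench, which keeps the β,γ-alkene unconjugated and C5 unepimerised.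

**Step 8**
Reactants: 17 1-[(1R,2R,5R)-5-allyl-2-hydroxy-2-isopropyl-5-methylcyclopentyl]-3-methylbut-3-en-1-one
Product: 18 (3R,3aR,8aR)-3-hydroxy-3-isopropyl-6,8a-dimethyl-2,3,3a,5,8,8a-hexahydroazulen-4(1H)-one
Conditions: second-generation Grubbs catalyst RuCl2(=CHPh)(PCy3)(H2IMes) (5 mol %), 1,4-benzoquinone (10 mol %), CH2Cl2 (5 mM), 40 °C
Reagents that add atoms: none
Why: Ring-closing metathesis of a monosubstituted with a 1,1-disubstituted alkene forms the trisubstituted C8=C9 bond and the seven-membered ring; the two tethers are trans on the cyclopentane and of the right length for the trans-fused bicyclo[5.3.0]decene, and the neutral medium (quinone against ruthenium hydrides) leaves the β-hydroxy ketone and the alkene position intact.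

**Step 9**
Reactants: 18 (3R,3aR,8aR)-3-hydroxy-3-isopropyl-6,8a-dimethyl-2,3,3a,5,8,8a-hexahydroazulen-4(1H)-one
Product: 19 (3R,3aS,4S,8aR)-3-isopropyl-6,8a-dimethyl-1,2,3,3a,4,5,8,8a-octahydroazulene-3,4-diol
Conditions: Me4NBH(OAc)3 (5 equiv), MeCN/AcOH 1:1, −30 → −20 °C; aq. Rochelle salt, NaHCO3
Reagents that add atoms: none
Why: Evans–Saksena hydroxyl-directed reduction: the C4 hydroxyl exchanges onto boron and hydride is delivered through a six-membered transition state to the carbonyl face on which the C4–O bond lies (the face that also holds C1), the trans ring fusion fixing the sign of the O–C4–C5–C6 torsion, so the new C6–O bond ends trans to C4–O and cis to H5 (6S); the reagent does not reduce a ketone it cannot bind, so an undirected pathway should not compete.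

**Step 10**
Reactants: 19 (3R,3aS,4S,8aR)-3-isopropyl-6,8a-dimethyl-1,2,3,3a,4,5,8,8a-octahydroazulene-3,4-diol; 20 O-acetylsalicyloyl chloride
Product: 21 (3R,3aS,4S,8aR)-3-hydroxy-3-isopropyl-6,8a-dimethyl-1,2,3,3a,4,5,8,8a-octahydroazulen-4-yl 2-acetoxybenzoate
Conditions: 2-AcOC6H4COCl (1.5 equiv), pyridine (3 equiv), DMAP (0.2 equiv), CH2Cl2, 0 → 23 °C
Reagents that add atoms: O-acetylsalicyloyl chloride, CC(=O)Oc1ccccc1C(Cl)=O
Why: DMAP-catalysed esterification with an acid chloride occurs only at the secondary C6 hydroxyl, the tertiary C4 hydroxyl next to isopropyl being inert, and the phenol is carried as its acetate so the reagent cannot acylate itself; configuration at C6 is retained.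

**Step 11**
Reactants: 21 (3R,3aS,4S,8aR)-3-hydroxy-3-isopropyl-6,8a-dimethyl-1,2,3,3a,4,5,8,8a-octahydroazulen-4-yl 2-acetoxybenzoate
Product: 22 (3R,3aS,4S,8aR)-3-hydroxy-3-isopropyl-6,8a-dimethyl-1,2,3,3a,4,5,8,8a-octahydroazulen-4-yl 2-hydroxybenzoate (CNP0379621.1)
Conditions: K2CO3 (0.2 equiv), MeOH, 0 °C, 30 min; AcOH quench
Reagents that add atoms: none
Why: Base-catalysed methanolysis (transesterification) removes the aryl acetate, which is far more reactive than the hindered secondary alkyl salicylate; the freed ortho-phenol hydrogen-bonds to the ester carbonyl and deactivates it further.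

**Compound list**
1 | 3-ethoxycyclopent-2-en-1-one | CCOC1=CC(=O)CC1 | starting material
2 | allylmagnesium bromide | C=CC[Mg]Br | starting material
3 | 1-allyl-3-ethoxycyclopent-2-en-1-ol (racemic; present as its magnesium alkoxide until the acid quench) | C=CCC1(O)C=C(OCC)CC1 | intermediate (not isolated)
4 | 3-allylcyclopent-2-en-1-one | C=CCC1=CC(=O)CC1 | intermediate
5 | trimethylaluminium | C[Al](C)C | starting material
6 | dimethylaluminium enolate of 7 (O–Al on C1, C1=C2 towards the quaternary carbon) | C=CC[C@@]1(C)CCC(O[Al](C)C)=C1 | intermediate (not isolated)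
7 | (R)-3-allyl-3-methylcyclopentan-1-one | C=CC[C@@]1(C)CCC(=O)C1 | intermediate
8 | isobutyryl chloride (2-methylpropanoyl chloride) | CC(C)C(Cl)=O | starting material
9 | (4S)-4-allyl-2-isobutyryl-4-methylcyclopentan-1-one (C2 epimers and enol forms) | C=CC[C@@]1(C)CC(C(=O)C(C)C)C(=O)C1 | intermediate
10 | (R)-3-allyl-3,7-dimethyl-6-oxooctanoic acid | C=CC[C@@](C)(CCC(=O)C(C)C)CC(O)=O | intermediate (key-step precursor)
11 | mixed anhydride of 10 with p-toluenesulfonic acid | C=CC[C@@](C)(CCC(=O)C(C)C)CC(=O)OS(=O)(=O)c1ccc(C)cc1 | intermediate (not isolated)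
12 | (1R,2R,5R)-2-allyl-5-isopropyl-2-methyl-6-oxabicyclo[3.2.0]heptan-7-one (cis-fused β-lactone; lactone carbonyl cis to the C2 methyl, trans to allyl) | C=CC[C@@]1(C)CC[C@]2(C(C)C)OC(=O)[C@H]12 | intermediate (key-step product)
13 | N,O-dimethylhydroxylamine hydrochloride | CNOC.Cl | starting material
14 | (1R,2R,5R)-5-allyl-2-hydroxy-2-isopropyl-N-methoxy-N,5-dimethylcyclopentane-1-carboxamide | C=CC[C@@]1(C)CC[C@@](O)(C(C)C)[C@@H]1C(=O)N(C)OC | intermediate
15 | methallylmagnesium chloride ((2-methylallyl)magnesium chloride) | CC(=C)C[Mg]Cl | starting material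
16 | bis(chloromagnesium) salt of the tetrahedral adduct of 14 with the methallyl group (N-methoxy-N-methyl hemiaminal; carbinolamine carbon undefined) | C=CC[C@@]1(C)CC[C@@](O[Mg]Cl)(C(C)C)[C@@H]1C(O[Mg]Cl)(CC(C)=C)N(C)OC | intermediate (not isolated)
17 | 1-[(1R,2R,5R)-5-allyl-2-hydroxy-2-isopropyl-5-methylcyclopentyl]-3-methylbut-3-en-1-one | C=CC[C@@]1(C)CC[C@@](O)(C(C)C)[C@@H]1C(=O)CC(C)=C | intermediate
18 | (3R,3aR,8aR)-3-hydroxy-3-isopropyl-6,8a-dimethyl-2,3,3a,5,8,8a-hexahydroazulen-4(1H)-one (trans-fused) | CC1=CC[C@@]2(C)CC[C@@](O)(C(C)C)[C@@H]2C(=O)C1 | intermediate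
19 | (3R,3aS,4S,8aR)-3-isopropyl-6,8a-dimethyl-1,2,3,3a,4,5,8,8a-octahydroazulene-3,4-diol | CC1=CC[C@@]2(C)CC[C@@](O)(C(C)C)[C@@H]2[C@@H](O)C1 | intermediate
20 | O-acetylsalicyloyl chloride (2-acetoxybenzoyl chloride) | CC(=O)Oc1ccccc1C(Cl)=O | starting material
21 | (3R,3aS,4S,8aR)-3-hydroxy-3-isopropyl-6,8a-dimethyl-1,2,3,3a,4,5,8,8a-octahydroazulen-4-yl 2-acetoxybenzoate | CC1=CC[C@@]2(C)CC[C@@](O)(C(C)C)[C@@H]2[C@@H](OC(=O)c2ccccc2OC(C)=O)C1 | intermediate
22 | (3R,3aS,4S,8aR)-3-hydroxy-3-isopropyl-6,8a-dimethyl-1,2,3,3a,4,5,8,8a-octahydroazulen-4-yl 2-hydroxybenzoate | CC1=CC[C@@]2(C)CC[C@@](O)(C(C)C)[C@@H]2[C@@H](OC(=O)c2ccccc2O)C1 | target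

**Total step count:** 11. **Longest linear sequence:** 11 steps (from 1).

**Steps most likely to fail**

Step 5. The aldol addition of the catalyst-bound enolate, which sits next to the quaternary carbon, to the hindered isopropyl ketone may be slower than ketene formation and oligomerisation, or the catalyst may not fully decide the face relative to C1. The fallback replaces ammonium-enolate catalysis by a stoichiometric lithium thioester enolate. It sets out from 10, which PhSH, DCC and DMAP would convert into S-phenyl (R)-3-allyl-3,7-dimethyl-6-oxooctanethioate F1. LiHMDS in THF at −78 °C should remove the more acidic thioester α-proton; the enolate adds to the ketone within the molecule and, on warming to 0 °C, the aldolate expels thiophenoxide and closes the β-lactone (the known thioester-enolate route to β-lactones from ketones). The four-membered ring again forces the cis fusion. With no catalyst to choose the face, 12 would be accompanied by its C4,C5-diastereomer (1S,2R,5S)-2-allyl-5-isopropyl-2-methyl-6-oxabicyclo[3.2.0]heptan-7-one F2, to be removed by chromatography. The route is rejoined at 12.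

Step 9. Ligand exchange of the hindered tertiary C4 hydroxyl onto boron may be too slow, so the ketone is not reduced or the β,γ-alkene migrates in the acidic medium before reduction. The fallback gives up internal delivery and corrects C6 during esterification. It sets out from 18, which an external hydride (LiBH(s-Bu)3, THF, −78 °C) would reduce; attack from the face away from the angular methyl and the C4 oxygen is expected to give the C6 epimer (3R,3aS,4R,8aR)-3-isopropyl-6,8a-dimethyl-1,2,3,3a,4,5,8,8a-octahydroazulene-3,4-diol F3. A Mitsunobu esterification of F3 with 2-acetoxybenzoic acid (PPh3, diisopropyl azodicarboxylate, toluene) inverts C6 and delivers 21 directly, where the route is rejoined. If the external hydride gave 19 instead, step 10 would simply follow.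

Step 2. Methyl transfer to the five-membered enone may be slow or poorly face-selective, and the allyl double bond may drift into conjugation under the Lewis-acidic conditions. The fallback moves the source of the C1 configuration from the conjugate addition to the key step. It sets out from 4, which Me2CuLi with TMSCl in THF at −78 °C (then acid) would convert into racemic 3-allyl-3-methylcyclopentan-1-one F4. The conditions of steps 3 and 4 would then give racemic 4-allyl-2-isobutyryl-4-methylcyclopentan-1-one F5 and racemic 3-allyl-3,7-dimethyl-6-oxooctanoic acid F6. Under the step 5 conditions the enantiopure isothiourea fixes C4 and C5 in both enantiomers of F6, so the two enantiomers diverge into diastereomers: 12 and (1R,2S,5R)-2-allyl-5-isopropyl-2-methyl-6-oxabicyclo[3.2.0]heptan-7-one F7. These would be separated by chromatography and the route rejoined at 12, at the cost of half the material. The same separation would purge any minor enantiomer left by an imperfect step 2.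

**Further compounds**
F1 | step 5 | S-phenyl (R)-3-allyl-3,7-dimethyl-6-oxooctanethioate | C=CC[C@@](C)(CCC(=O)C(C)C)CC(=O)Sc1ccccc1
F2 | step 5 | (1S,2R,5S)-2-allyl-5-isopropyl-2-methyl-6-oxabicyclo[3.2.0]heptan-7-one | C=CC[C@@]1(C)CC[C@@]2(C(C)C)OC(=O)[C@@H]12
F3 | step 9 | (3R,3aS,4R,8aR)-3-isopropyl-6,8a-dimethyl-1,2,3,3a,4,5,8,8a-octahydroazulene-3,4-diol | CC1=CC[C@@]2(C)CC[C@@](O)(C(C)C)[C@@H]2[C@H](O)C1
F4 | step 2 | rac-3-allyl-3-methylcyclopentan-1-one | C=CCC1(C)CCC(=O)C1
F5 | step 2 | rac-4-allyl-2-isobutyryl-4-methylcyclopentan-1-one | C=CCC1(C)CC(C(=O)C(C)C)C(=O)C1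
F6 | step 2 | rac-3-allyl-3,7-dimethyl-6-oxooctanoic acid | C=CCC(C)(CCC(=O)C(C)C)CC(O)=O
F7 | step 2 | (1R,2S,5R)-2-allyl-5-isopropyl-2-methyl-6-oxabicyclo[3.2.0]heptan-7-one | C=CC[C@]1(C)CC[C@]2(C(C)C)OC(=O)[C@H]12
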